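**Retrosynthetic overview**

1. Target 27 comes from global desilylation of acid 26. The C12 acid is made from the C7 isopropenyl group of 23 (SeO2, then two oxidations), and the C8 ester from Yamaguchi acylation of alcohol 18 with acid 21.
2. The only ring, the cyclohexane, is closed once: an intramolecular carbonyl-ene reaction of acyclic aldehyde 15 forms C6–C7 and sets C6 and C7 (16).
3. Aldehyde 15 comes from a proposed iridium/isothiourea allylic alkylation of active ester 12 with (E)-allyl carbonate 7. This forms C5–C10, sets the C5 tertiary and C10 quaternary centres, and delivers the vinyl group.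
4. Carbonate 7 comes from prenal 1 (asymmetric propargylation sets C8, carboalumination sets the (E)-alkene); 12 from monomethyl itaconate 8; 21 from ethyl 2-(hydroxymethyl)acrylate 19.

Atom labels C1 to C15 follow elemane numbering: C10 is the quaternary carbon (methyl C14, vinyl C1=C2), C5 bears C4(=C3)–C15–O, C6 bears OH, C7 bears C11(=C13)–C12, C8 bears the acyloxy group, C9 is CH2.

Abbreviations: TES-oxy = (triethylsilyl)oxy; TBS-oxy = [tert-butyl(dimethyl)silyl]oxy; TBDPS-oxy = [tert-butyl(diphenyl)silyl]oxy; PFP = pentafluorophenyl; TRIP = 3,3'-bis(2,4,6-triisopropylphenyl)-1,1'-binaphthalene-2,2'-diyl hydrogen phosphate; BTM = benzotetramisole (2-phenyl-2,3-dihydroimidazo[2,1-b][1,3]benzothiazole); L1 = O,O'-(1,1'-binaphthalene-2,2'-diyl) N,N-bis(1-phenylethyl)phosphoramidite; DMP = Dess–Martin periodinane; PPTS = pyridinium p-toluenesulfonate; DCC = N,N'-dicyclohexylcarbodiimide; DMAP = 4-(dimethylamino)pyridine.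

Assumption: the enantiomers of TRIP, BTM and L1 named below are assigned by analogy with their sense on simpler substrates; if the first intermediate shows the opposite sense, the mirror-image catalyst is used and nothing else changes.

**Route**

Step 1
Reactants: 1 3-methylbut-2-enal (prenal); 2 allenylboronic acid pinacol ester
Product: 3 (4S)-6-methylhept-5-en-1-yn-4-ol
Conditions: (S)-TRIP (5 mol %), 4 Å MS, toluene, −20 °C; aq. NaHCO3 work-up
Reagents that add atoms: none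
Why: Chiral-phosphoric-acid-catalysed propargylation, in which the allenylboronate adds through a six-membered SE2' transition state while the catalyst binds the boronate oxygen and the formyl hydrogen and exposes the Si face of prenal, setting C8 as (S).

Step 2
Reactants: 3 (4S)-6-methylhept-5-en-1-yn-4-ol
Product: 4 triethyl{[(4S)-6-methylhept-5-en-1-yn-4-yl]oxy}silane
Conditions: TESCl, imidazole, DMF, 0 °C → rt
Reagents that add atoms: chlorotriethylsilane, CC[Si](Cl)(CC)CC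
Why: Standard silylation of a secondary alcohol; TES tolerates organoaluminium reagents and can later be removed in the presence of TBS and TBDPS ethers.

Step 3
Reactants: 4 triethyl{[(4S)-6-methylhept-5-en-1-yn-4-yl]oxy}silane
Product: 6 (2E,5S)-3,7-dimethyl-5-(TES-oxy)octa-2,6-dien-1-ol, via alkenyldimethylalane 5 (not isolated)
Conditions: Me3Al (2.5 equiv), Cp2ZrCl2 (0.25 equiv), CH2Cl2, 0 °C → rt; then (CH2O)n, THF, 0 °C → rt
Reagents that add atoms: trimethylaluminium, C[Al](C)C; formaldehyde (from paraformaldehyde), C=O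
Why: Zirconium-catalysed Negishi carboalumination adds methyl and aluminium syn across the terminal alkyne (methyl to the internal carbon) and the alkenylalane traps formaldehyde with retention, so only the (E)-trisubstituted alkene forms.

Step 4
Reactants: 6 (2E,5S)-3,7-dimethyl-5-(TES-oxy)octa-2,6-dien-1-ol
Product: 7 tert-butyl (2E,5S)-3,7-dimethyl-5-(TES-oxy)octa-2,6-dien-1-yl carbonate
Conditions: Boc2O (1.3 equiv), DMAP (10 mol %), CH2Cl2, 0 °C → rt
Reagents that add atoms: di-tert-butyl dicarbonate, CC(C)(C)OC(=O)OC(=O)OC(C)(C)C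
Why: DMAP-catalysed acylation of the primary allylic alcohol gives the tert-butyl carbonate, whose tert-butoxide leaving-group fragment serves as the base in step 9.

Step 5
Reactants: 8 monomethyl itaconate (4-methoxy-2-methylidene-4-oxobutanoic acid)
Product: 9 methyl 3-(hydroxymethyl)but-3-enoate
Conditions: BH3·THF (1.1 equiv), THF, −10 → 0 °C; H2O quench
Reagents that add atoms: none
Why: Chemoselective borane reduction, since borane reduces a free carboxylic acid much faster than a methyl ester or an electron-poor alkene.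

Step 6
Reactants: 9 methyl 3-(hydroxymethyl)but-3-enoate
Product: 10 methyl 3-[(TBDPS-oxy)methyl]but-3-enoate
Conditions: TBDPSCl, imidazole, CH2Cl2, 0 °C → rt
Reagents that add atoms: tert-butyl(chloro)diphenylsilane, CC(C)(C)[Si](Cl)(c1ccccc1)c1ccccc1
Why: Standard silylation of the primary allylic alcohol, done at once to prevent lactonisation; TBDPS is chosen for its acid stability in step 14.

Step 7
Reactants: 10 methyl 3-[(TBDPS-oxy)methyl]but-3-enoate
Product: 11 3-[(TBDPS-oxy)methyl]but-3-enoic acid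
Conditions: LiOH·H2O (1.5 equiv), THF/H2O 3:1, 0 °C; then aq. HCl to pH 4
Reagents that add atoms: lithium hydroxide, [Li+].[OH-]
Why: Saponification of the unhindered methyl ester at 0 °C outruns base-induced migration of the beta,gamma double bond, and the carboxylate formed is no longer acidic at the alpha carbon.

Step 8
Reactants: 11 3-[(TBDPS-oxy)methyl]but-3-enoic acid
Product: 12 pentafluorophenyl 3-[(TBDPS-oxy)methyl]but-3-enoate
Conditions: C6F5OH, DCC, CH2Cl2, 0 °C → rt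
Reagents that add atoms: pentafluorophenol, Oc1c(F)c(F)c(F)c(F)c1F
Why: Carbodiimide coupling without DMAP gives the active ester needed for acyl transfer to the isothiourea catalyst without isomerising the alkene.

Step 9
Reactants: 7 tert-butyl (2E,5S)-3,7-dimethyl-5-(TES-oxy)octa-2,6-dien-1-yl carbonate; 12 pentafluorophenyl 3-[(TBDPS-oxy)methyl]but-3-enoate
Product: 13 pentafluorophenyl (2R,3S,5S)-3-ethenyl-3,7-dimethyl-2-[3-(TBDPS-oxy)prop-1-en-2-yl]-5-(TES-oxy)oct-6-enoate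
Conditions: [Ir(cod)Cl]2 (2.5 mol %), (Ra,R,R)-L1 (5 mol %, pre-activated with n-PrNH2), (R)-BTM (10 mol %), THF, 0 °C → rt, 48 h
Reagents that add atoms: none
Why: Proposed new method: two catalysts act together and each fixes one centre — the complex formed from [Ir(cod)Cl]2 and L1 (monovalent iridium) ionises (E)-carbonate 7 to a trivalent iridium allyl complex whose disubstituted terminus keeps its syn/anti geometry (exchange would need a tertiary sigma-allyl) while its two faces equilibrate through the primary terminus, and BTM turns active ester 12 into a conformationally locked acyl-ammonium enolate (deprotonated by the tert-butoxide released from 7) that attacks the more substituted allyl terminus through its alpha carbon before pentafluorophenoxide releases the catalyst, so the ligand sets C10 (S), BTM sets C5 (R) and branched attack delivers the vinyl group; the closest known reaction types are the synergistic iridium/isothiourea allylic alkylation of aryl acetic pentafluorophenyl esters with monosubstituted allyl carbonates and iridium-catalysed quaternary-forming alkylations of trisubstituted allyl carbonates with malonates, neither shown for an alkenyl acetic ester joined to an alkyl,alkyl-disubstituted allyl terminus.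

Step 10
Reactants: 13 pentafluorophenyl (2R,3S,5S)-3-ethenyl-3,7-dimethyl-2-[3-(TBDPS-oxy)prop-1-en-2-yl]-5-(TES-oxy)oct-6-enoate
Product: 14 (2R,3S,5S)-3-ethenyl-3,7-dimethyl-2-[3-(TBDPS-oxy)prop-1-en-2-yl]-5-(TES-oxy)oct-6-en-1-ol
Conditions: LiBH4 (2 equiv), THF, 0 °C → rt
Reagents that add atoms: none
Why: Hydride reduction of the activated aryl ester to the primary alcohol proceeds under mild conditions that leave the silyl ethers and the alpha stereocentre untouched.

Step 11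
Reactants: 14 (2R,3S,5S)-3-ethenyl-3,7-dimethyl-2-[3-(TBDPS-oxy)prop-1-en-2-yl]-5-(TES-oxy)oct-6-en-1-ol
Product: 15 (2R,3S,5S)-3-ethenyl-3,7-dimethyl-2-[3-(TBDPS-oxy)prop-1-en-2-yl]-5-(TES-oxy)oct-6-enal
Conditions: DMP (1.2 equiv), CH2Cl2, 0 °C, 30 min; used at once
Reagents that add atoms: none
Why: Dess–Martin oxidation is mild enough to give the alpha-branched beta,gamma-unsaturated aldehyde without epimerisation at C5 or migration of the double bond.

Step 12
Reactants: 15 (2R,3S,5S)-3-ethenyl-3,7-dimethyl-2-[3-(TBDPS-oxy)prop-1-en-2-yl]-5-(TES-oxy)oct-6-enal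
Product: 16 (1R,2R,3S,5S,6S)-3-ethenyl-3-methyl-6-(prop-1-en-2-yl)-2-[3-(TBDPS-oxy)prop-1-en-2-yl]-5-(TES-oxy)cyclohexan-1-ol
Conditions: Me2AlCl (1.5 equiv), CH2Cl2, −78 → −40 °C
Reagents that add atoms: none
Why: Lewis-acid-promoted intramolecular carbonyl-ene reaction (citronellal-to-isopulegol type) through a chair transition state with the C5 side chain, the C8 silyloxy group and the vinyl group equatorial and the C10 methyl axial, so the new C6 hydroxyl (R) and C7 isopropenyl group (S) form equatorial and trans to each other and to their neighbours.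

Step 13
Reactants: 16 (1R,2R,3S,5S,6S)-3-ethenyl-3-methyl-6-(prop-1-en-2-yl)-2-[3-(TBDPS-oxy)prop-1-en-2-yl]-5-(TES-oxy)cyclohexan-1-ol
Product: 17 (1R,2R,3S,5S,6R)-1-(TBS-oxy)-3-ethenyl-3-methyl-6-(prop-1-en-2-yl)-2-[3-(TBDPS-oxy)prop-1-en-2-yl]-5-(TES-oxy)cyclohexane
Conditions: TBSOTf, 2,6-lutidine, CH2Cl2, −78 → 0 °C
Reagents that add atoms: tert-butyldimethylsilyl trifluoromethanesulfonate, CC(C)(C)[Si](C)(C)OS(=O)(=O)C(F)(F)F
Why: Silyl triflate silylation is strong enough for the hindered equatorial C6 hydroxyl and leaves the TES ether intact.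

Step 14
Reactants: 17 (1R,2R,3S,5S,6R)-1-(TBS-oxy)-3-ethenyl-3-methyl-6-(prop-1-en-2-yl)-2-[3-(TBDPS-oxy)prop-1-en-2-yl]-5-(TES-oxy)cyclohexane
Product: 18 (1S,2R,3R,4R,5S)-3-(TBS-oxy)-5-ethenyl-5-methyl-2-(prop-1-en-2-yl)-4-[3-(TBDPS-oxy)prop-1-en-2-yl]cyclohexan-1-ol
Conditions: PPTS (0.2 equiv), MeOH/CH2Cl2 1:1, 0 °C
Reagents that add atoms: none
Why: Selective acid methanolysis, since the secondary TES ether cleaves far faster than the hindered secondary TBS ether and the primary TBDPS ether, freeing only the C8 hydroxyl.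

Step 15
Reactants: 19 ethyl 2-(hydroxymethyl)prop-2-enoate
Product: 20 ethyl 2-[(TBS-oxy)methyl]prop-2-enoate
Conditions: TBSCl, imidazole, CH2Cl2, 0 °C → rt
Reagents that add atoms: tert-butyl(chloro)dimethylsilane, CC(C)(C)[Si](C)(C)Cl
Why: Standard silylation of the primary allylic alcohol of the side-chain precursor.

Step 16
Reactants: 20 ethyl 2-[(TBS-oxy)methyl]prop-2-enoate
Product: 21 2-[(TBS-oxy)methyl]prop-2-enoic acid
Conditions: LiOH·H2O, THF/H2O, 0 °C → rt; then aq. HCl to pH 4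
Reagents that add atoms: lithium hydroxide, [Li+].[OH-]
Why: Saponification of the ethyl ester; the TBS ether and the acrylate double bond survive cold aqueous hydroxide.

Step 17
Reactants: 18 (1S,2R,3R,4R,5S)-3-(TBS-oxy)-5-ethenyl-5-methyl-2-(prop-1-en-2-yl)-4-[3-(TBDPS-oxy)prop-1-en-2-yl]cyclohexan-1-ol; 21 2-[(TBS-oxy)methyl]prop-2-enoic acid
Product: 23 (1S,2R,3R,4R,5S)-3-(TBS-oxy)-5-ethenyl-5-methyl-2-(prop-1-en-2-yl)-4-[3-(TBDPS-oxy)prop-1-en-2-yl]cyclohexyl 2-[(TBS-oxy)methyl]prop-2-enoate, via mixed anhydride 22 (not isolated)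
Conditions: 21, 2,4,6-trichlorobenzoyl chloride, Et3N, toluene, rt; then 18, DMAP, toluene, rt
Reagents that add atoms: none
Why: Yamaguchi esterification acylates the only free hydroxyl (C8) through the mixed anhydride and DMAP without touching any stereocentre.

Step 18
Reactants: 23 (1S,2R,3R,4R,5S)-3-(TBS-oxy)-5-ethenyl-5-methyl-2-(prop-1-en-2-yl)-4-[3-(TBDPS-oxy)prop-1-en-2-yl]cyclohexyl 2-[(TBS-oxy)methyl]prop-2-enoate
Product: 24 (1S,2R,3R,4R,5S)-3-(TBS-oxy)-5-ethenyl-2-(3-hydroxyprop-1-en-2-yl)-5-methyl-4-[3-(TBDPS-oxy)prop-1-en-2-yl]cyclohexyl 2-[(TBS-oxy)methyl]prop-2-enoate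
Conditions: SeO2 (0.5 equiv), t-BuOOH (3 equiv), salicylic acid (10 mol %), CH2Cl2, rt
Reagents that add atoms: selenium dioxide, O=[Se]=O; tert-butyl hydroperoxide, CC(C)(C)OO
Why: Selenium dioxide allylic oxidation (ene reaction then [2,3]-shift) attacks the methyl of the most electron-rich 1,1-disubstituted alkene, because the other two are deactivated by an allylic silyloxy group or an ester and the vinyl group has no allylic hydrogen.

Step 19
Reactants: 24 (1S,2R,3R,4R,5S)-3-(TBS-oxy)-5-ethenyl-2-(3-hydroxyprop-1-en-2-yl)-5-methyl-4-[3-(TBDPS-oxy)prop-1-en-2-yl]cyclohexyl 2-[(TBS-oxy)methyl]prop-2-enoate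
Product: 25 (1S,2R,3R,4R,5S)-3-(TBS-oxy)-5-ethenyl-5-methyl-2-(3-oxoprop-1-en-2-yl)-4-[3-(TBDPS-oxy)prop-1-en-2-yl]cyclohexyl 2-[(TBS-oxy)methyl]prop-2-enoate
Conditions: DMP (1.3 equiv), CH2Cl2, 0 °C → rt
Reagents that add atoms: none
Why: Dess–Martin oxidation of the only free (primary allylic) alcohol gives the enal, and any enal already formed in step 18 converges here.

Step 20
Reactants: 25 (1S,2R,3R,4R,5S)-3-(TBS-oxy)-5-ethenyl-5-methyl-2-(3-oxoprop-1-en-2-yl)-4-[3-(TBDPS-oxy)prop-1-en-2-yl]cyclohexyl 2-[(TBS-oxy)methyl]prop-2-enoate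
Product: 26 2-[(1R,2R,3R,4S,6S)-2-(TBS-oxy)-4-ethenyl-4-methyl-3-[3-(TBDPS-oxy)prop-1-en-2-yl]-6-({2-[(TBS-oxy)methyl]prop-2-enoyl}oxy)cyclohexyl]prop-2-enoic acid
Conditions: NaClO2, NaH2PO4, 2-methylbut-2-ene, t-BuOH/H2O, 0 °C → rt
Reagents that add atoms: sodium chlorite, [Na+].[O-]Cl=O
Why: Pinnick oxidation converts the alpha-methylene aldehyde to the acid while the alkene scavenger protects the other double bonds from hypochlorous acid.

Step 21
Reactants: 26 2-[(1R,2R,3R,4S,6S)-2-(TBS-oxy)-4-ethenyl-4-methyl-3-[3-(TBDPS-oxy)prop-1-en-2-yl]-6-({2-[(TBS-oxy)methyl]prop-2-enoyl}oxy)cyclohexyl]prop-2-enoic acid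
Product: 27 2-[(1S,2R,3R,4S,6S)-4-ethenyl-2-hydroxy-6-{[2-(hydroxymethyl)prop-2-enoyl]oxy}-3-(3-hydroxyprop-1-en-2-yl)-4-methylcyclohexyl]prop-2-enoic acid
Conditions: HF·pyridine, excess pyridine, THF, 0 °C → rt
Reagents that add atoms: none
Why: Fluoride-mediated global desilylation under pyridine buffering removes all three silyl groups while avoiding acid-catalysed lactonisation of the C6 hydroxy acid and cleavage or migration of the C8 ester.

**Compound list**

1 | 3-methylbut-2-enal (prenal) | CC(C)=CC=O | starting material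
2 | allenylboronic acid pinacol ester (4,4,5,5-tetramethyl-2-(propa-1,2-dien-1-yl)-1,3,2-dioxaborolane) | C=C=CB1OC(C)(C)C(C)(C)O1 | starting material
3 | (4S)-6-methylhept-5-en-1-yn-4-ol | C#CC[C@H](O)C=C(C)C | intermediate
4 | triethyl{[(4S)-6-methylhept-5-en-1-yn-4-yl]oxy}silane | C#CC[C@H](O[Si](CC)(CC)CC)C=C(C)C | intermediate
5 | [(1E,4S)-2,6-dimethyl-4-(TES-oxy)hepta-1,5-dien-1-yl]dimethylalumane (alkenyldimethylalane, not isolated) | C[Al](C)/C=C(\C)C[C@H](O[Si](CC)(CC)CC)C=C(C)C | intermediate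
6 | (2E,5S)-3,7-dimethyl-5-(TES-oxy)octa-2,6-dien-1-ol | OC/C=C(\C)C[C@H](O[Si](CC)(CC)CC)C=C(C)C | intermediate
7 | tert-butyl (2E,5S)-3,7-dimethyl-5-(TES-oxy)octa-2,6-dien-1-yl carbonate | CC(C)(C)OC(=O)OC/C=C(\C)C[C@H](O[Si](CC)(CC)CC)C=C(C)C | intermediate
8 | monomethyl itaconate (4-methoxy-2-methylidene-4-oxobutanoic acid) | COC(=O)CC(=C)C(=O)O | starting material
9 | methyl 3-(hydroxymethyl)but-3-enoate | COC(=O)CC(=C)CO | intermediate
10 | methyl 3-[(TBDPS-oxy)methyl]but-3-enoate | COC(=O)CC(=C)CO[Si](c1ccccc1)(c1ccccc1)C(C)(C)C | intermediate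
11 | 3-[(TBDPS-oxy)methyl]but-3-enoic acid | OC(=O)CC(=C)CO[Si](c1ccccc1)(c1ccccc1)C(C)(C)C | intermediate
12 | pentafluorophenyl 3-[(TBDPS-oxy)methyl]but-3-enoate | O=C(CC(=C)CO[Si](c1ccccc1)(c1ccccc1)C(C)(C)C)Oc1c(F)c(F)c(F)c(F)c1F | intermediate
13 | pentafluorophenyl (2R,3S,5S)-3-ethenyl-3,7-dimethyl-2-[3-(TBDPS-oxy)prop-1-en-2-yl]-5-(TES-oxy)oct-6-enoate | C=C[C@](C)(C[C@H](O[Si](CC)(CC)CC)C=C(C)C)[C@@H](C(=O)Oc1c(F)c(F)c(F)c(F)c1F)C(=C)CO[Si](c1ccccc1)(c1ccccc1)C(C)(C)C | intermediate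
14 | (2R,3S,5S)-3-ethenyl-3,7-dimethyl-2-[3-(TBDPS-oxy)prop-1-en-2-yl]-5-(TES-oxy)oct-6-en-1-ol | C=C[C@](C)(C[C@H](O[Si](CC)(CC)CC)C=C(C)C)[C@@H](CO)C(=C)CO[Si](c1ccccc1)(c1ccccc1)C(C)(C)C | intermediate
15 | (2R,3S,5S)-3-ethenyl-3,7-dimethyl-2-[3-(TBDPS-oxy)prop-1-en-2-yl]-5-(TES-oxy)oct-6-enal | C=C[C@](C)(C[C@H](O[Si](CC)(CC)CC)C=C(C)C)[C@@H](C=O)C(=C)CO[Si](c1ccccc1)(c1ccccc1)C(C)(C)C | intermediate
16 | (1R,2R,3S,5S,6S)-3-ethenyl-3-methyl-6-(prop-1-en-2-yl)-2-[3-(TBDPS-oxy)prop-1-en-2-yl]-5-(TES-oxy)cyclohexan-1-ol | C=C[C@]1(C)C[C@H](O[Si](CC)(CC)CC)[C@@H](C(C)=C)[C@H](O)[C@H]1C(=C)CO[Si](c1ccccc1)(c1ccccc1)C(C)(C)C | intermediate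
17 | (1R,2R,3S,5S,6R)-1-(TBS-oxy)-3-ethenyl-3-methyl-6-(prop-1-en-2-yl)-2-[3-(TBDPS-oxy)prop-1-en-2-yl]-5-(TES-oxy)cyclohexane | C=C[C@]1(C)C[C@H](O[Si](CC)(CC)CC)[C@@H](C(C)=C)[C@H](O[Si](C)(C)C(C)(C)C)[C@H]1C(=C)CO[Si](c1ccccc1)(c1ccccc1)C(C)(C)C | intermediate
18 | (1S,2R,3R,4R,5S)-3-(TBS-oxy)-5-ethenyl-5-methyl-2-(prop-1-en-2-yl)-4-[3-(TBDPS-oxy)prop-1-en-2-yl]cyclohexan-1-ol | C=C[C@]1(C)C[C@H](O)[C@@H](C(C)=C)[C@H](O[Si](C)(C)C(C)(C)C)[C@H]1C(=C)CO[Si](c1ccccc1)(c1ccccc1)C(C)(C)C | intermediate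
19 | ethyl 2-(hydroxymethyl)prop-2-enoate | CCOC(=O)C(=C)CO | starting material
20 | ethyl 2-[(TBS-oxy)methyl]prop-2-enoate | CCOC(=O)C(=C)CO[Si](C)(C)C(C)(C)C | intermediate
21 | 2-[(TBS-oxy)methyl]prop-2-enoic acid | OC(=O)C(=C)CO[Si](C)(C)C(C)(C)C | intermediate
22 | 2-[(TBS-oxy)methyl]prop-2-enoic 2,4,6-trichlorobenzoic anhydride (mixed anhydride, not isolated) | C=C(CO[Si](C)(C)C(C)(C)C)C(=O)OC(=O)c1c(Cl)cc(Cl)cc1Cl | intermediate
23 | (1S,2R,3R,4R,5S)-3-(TBS-oxy)-5-ethenyl-5-methyl-2-(prop-1-en-2-yl)-4-[3-(TBDPS-oxy)prop-1-en-2-yl]cyclohexyl 2-[(TBS-oxy)methyl]prop-2-enoate | C=C[C@]1(C)C[C@H](OC(=O)C(=C)CO[Si](C)(C)C(C)(C)C)[C@@H](C(C)=C)[C@H](O[Si](C)(C)C(C)(C)C)[C@H]1C(=C)CO[Si](c1ccccc1)(c1ccccc1)C(C)(C)C | intermediate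
24 | (1S,2R,3R,4R,5S)-3-(TBS-oxy)-5-ethenyl-2-(3-hydroxyprop-1-en-2-yl)-5-methyl-4-[3-(TBDPS-oxy)prop-1-en-2-yl]cyclohexyl 2-[(TBS-oxy)methyl]prop-2-enoate | C=C[C@]1(C)C[C@H](OC(=O)C(=C)CO[Si](C)(C)C(C)(C)C)[C@@H](C(=C)CO)[C@H](O[Si](C)(C)C(C)(C)C)[C@H]1C(=C)CO[Si](c1ccccc1)(c1ccccc1)C(C)(C)C | intermediate
25 | (1S,2R,3R,4R,5S)-3-(TBS-oxy)-5-ethenyl-5-methyl-2-(3-oxoprop-1-en-2-yl)-4-[3-(TBDPS-oxy)prop-1-en-2-yl]cyclohexyl 2-[(TBS-oxy)methyl]prop-2-enoate | C=C[C@]1(C)C[C@H](OC(=O)C(=C)CO[Si](C)(C)C(C)(C)C)[C@@H](C(=C)C=O)[C@H](O[Si](C)(C)C(C)(C)C)[C@H]1C(=C)CO[Si](c1ccccc1)(c1ccccc1)C(C)(C)C | intermediate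
26 | 2-[(1R,2R,3R,4S,6S)-2-(TBS-oxy)-4-ethenyl-4-methyl-3-[3-(TBDPS-oxy)prop-1-en-2-yl]-6-({2-[(TBS-oxy)methyl]prop-2-enoyl}oxy)cyclohexyl]prop-2-enoic acid | C=C[C@]1(C)C[C@H](OC(=O)C(=C)CO[Si](C)(C)C(C)(C)C)[C@@H](C(=C)C(=O)O)[C@H](O[Si](C)(C)C(C)(C)C)[C@H]1C(=C)CO[Si](c1ccccc1)(c1ccccc1)C(C)(C)C | intermediate
27 | 2-[(1S,2R,3R,4S,6S)-4-ethenyl-2-hydroxy-6-{[2-(hydroxymethyl)prop-2-enoyl]oxy}-3-(3-hydroxyprop-1-en-2-yl)-4-methylcyclohexyl]prop-2-enoic acid (CNP0509685.1) | C=C[C@]1(C)C[C@H](OC(=O)C(=C)CO)[C@@H](C(=C)C(=O)O)[C@H](O)[C@H]1C(=C)CO | target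

**Totals and risks**

Total step count: 21. Longest linear sequence: 15 steps (steps 1–4, 9–14 and 17–21, from prenal).

The three steps most likely to fail:

Step 9 (the proposed new step). Trisubstituted allyl carbonates ionise slowly on iridium, the C5–C10 bond is very crowded, and the allyl complex may instead eliminate to a diene, be attacked at the primary terminus, or be attacked by the gamma carbon of the dienolate; 12 may also isomerise into conjugation. The fallback uses known chemistry, sets out from allylic alcohol 6 and acid 11, and comes back to the route at alcohol 14. DCC/DMAP esterification gives (2E,5S)-3,7-dimethyl-5-(TES-oxy)octa-2,6-dien-1-yl 3-[(TBDPS-oxy)methyl]but-3-enoate F1. An enantioselective Ireland–Claisen rearrangement of its boron enolate follows; the enolate is made with a C2-symmetric 2-bromo-4,5-diphenyl-1,3-bis(p-tolylsulfonyl)-1,3,2-diazaborolidine (the enantiomer that gives the 2R,3S acid) and Et3N in toluene/hexane at −78 °C, then warmed to rt. The chair transition state, with the (E)-allyl unit and the enolate whose C4 is trans to the boron-bound oxygen, gives (2R,3S,5S)-3-ethenyl-3,7-dimethyl-2-[3-(TBDPS-oxy)prop-1-en-2-yl]-5-(TES-oxy)oct-6-enoic acid F2. LiAlH4 in THF at 0 °C reduces F2 to 14.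

Step 12. In the required chair the C8 silyloxy group lies anti to the forming bond and lowers the nucleophilicity of the alkene, and aldehyde 15 can epimerise at C5 or conjugate under Lewis acid. The fallback replaces the pericyclic closure by an organometallic one, sets out from aldehyde 15, and comes back at cyclohexanol 16. Ene-type chlorination of the trisubstituted alkene (N-chlorosuccinimide, PhSeCl 10 mol %, CH2Cl2, rt) gives (2R,3S,5S)-6-chloro-3-ethenyl-3,7-dimethyl-2-[3-(TBDPS-oxy)prop-1-en-2-yl]-5-(TES-oxy)oct-7-enal F3 (both C6 epimers). CrCl2 (divalent chromium, 4 equiv, THF, 0 °C → rt) then converts F3 into the primary allylchromium species, which adds to the aldehyde through C7 in a chair Nozaki–Hiyama transition state under neutral conditions and gives 16.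

Step 18. The oxidation must pick one of three 1,1-disubstituted alkenes and stop at the alcohol; attack at the C15 silyloxymethylene or at C7–H would erode the yield. The fallback changes the reaction type, sets out from ester 23, and comes back at enal 25. Ene-type chlorination of the isopropenyl group with hypochlorous acid (Ca(OCl)2, solid CO2, CH2Cl2/H2O, 0 °C) gives (1S,2R,3R,4R,5S)-3-(TBS-oxy)-2-(3-chloroprop-1-en-2-yl)-5-ethenyl-5-methyl-4-[3-(TBDPS-oxy)prop-1-en-2-yl]cyclohexyl 2-[(TBS-oxy)methyl]prop-2-enoate F4. Ganem oxidation of F4 (N-methylmorpholine N-oxide, NaI 10 mol %, MeCN, rt) gives 25 directly.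

**Further compounds**

F1 | step 9 | (2E,5S)-3,7-dimethyl-5-(TES-oxy)octa-2,6-dien-1-yl 3-[(TBDPS-oxy)methyl]but-3-enoate | C=C(CO[Si](c1ccccc1)(c1ccccc1)C(C)(C)C)CC(=O)OC/C=C(\C)C[C@H](O[Si](CC)(CC)CC)C=C(C)C
F2 | step 9 | (2R,3S,5S)-3-ethenyl-3,7-dimethyl-2-[3-(TBDPS-oxy)prop-1-en-2-yl]-5-(TES-oxy)oct-6-enoic acid | C=C[C@](C)(C[C@H](O[Si](CC)(CC)CC)C=C(C)C)[C@@H](C(=O)O)C(=C)CO[Si](c1ccccc1)(c1ccccc1)C(C)(C)C
F3 | step 12 | (2R,3S,5S)-6-chloro-3-ethenyl-3,7-dimethyl-2-[3-(TBDPS-oxy)prop-1-en-2-yl]-5-(TES-oxy)oct-7-enal (both C6 epimers) | C=C[C@](C)(C[C@H](O[Si](CC)(CC)CC)C(Cl)C(C)=C)[C@@H](C=O)C(=C)CO[Si](c1ccccc1)(c1ccccc1)C(C)(C)C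
F4 | step 18 | (1S,2R,3R,4R,5S)-3-(TBS-oxy)-2-(3-chloroprop-1-en-2-yl)-5-ethenyl-5-methyl-4-[3-(TBDPS-oxy)prop-1-en-2-yl]cyclohexyl 2-[(TBS-oxy)methyl]prop-2-enoate | C=C[C@]1(C)C[C@H](OC(=O)C(=C)CO[Si](C)(C)C(C)(C)C)[C@@H](C(=C)CCl)[C@H](O[Si](C)(C)C(C)(C)C)[C@H]1C(=C)CO[Si](c1ccccc1)(c1ccccc1)C(C)(C)C
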